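**Retrosynthetic overview** (chain locants C1 = CHBr … C8 = CH2Cl)
1. The oxirane, the only ring, is formed last by hydroxyl-directed epoxidation of the C3=C4 alkene (sets C3, C4 from C6).
2. The C7(Br)–C8(Cl) unit comes from an anti-Markovnikov bromochlorination of the C6 allylic alcohol (new Ti-mediated step; sets C7).
3. The (Z)-BrCH=C(Cl) unit comes from a silyl alkyne via the bromoalkyne and anti-addition of HCl.
4. C4–C5, C6–C7 and the C6 stereocentre are made in one Pd-induced 1,2-metallate shift (conjunctive coupling) of a vinyl/isopropenyl borate with an (E)-alkenyl iodide, then C–B oxidation.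
5. Fragments: isopropenyl-MgBr, vinyl-MgBr and 1-(trimethylsilyl)buta-1,3-diyne (methyl from AlMe3).

Assumption: 1-(trimethylsilyl)buta-1,3-diyne and the two Grignard solutions are bought as such.

**Step 1**
Reactants: 1 isopropenylmagnesium bromide
Product: 3 2-isopropenyl-4,4,5,5-tetramethyl-1,3,2-dioxaborolane, via isopropoxy borate complex 2 (not isolated)
Conditions: iPrOBpin, THF, −78 °C → rt; 1 M HCl; distil
Reagents that add atoms: 2-isopropoxy-4,4,5,5-tetramethyl-1,3,2-dioxaborolane, CC(C)OB1OC(C)(C)C(C)(C)O1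
Why: Grignard borylation; the alkenyl Grignard adds to boron and the tetracoordinate borate loses isopropoxide on acidic work-up (no stereocentre).

**Step 2**
Reactants: 4 1-(trimethylsilyl)buta-1,3-diyne
Product: 6 (E)-(4-iodo-3-methylbut-3-en-1-yn-1-yl)trimethylsilane, via alkenylalane 5 (not isolated)
Conditions: AlMe3 (2 equiv), Cp2ZrCl2 (0.25 equiv), CH2Cl2, 0 °C → rt; then I2, THF, −30 → 0 °C
Reagents that add atoms: trimethylaluminium, C[Al](C)C; iodine, II
Why: Zr-catalysed carboalumination (Negishi) adds Me–Al syn to the terminal alkyne only, with Al on the terminal carbon, and iodinolysis with retention fixes the E geometry (I cis to Me).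

**Step 3**
Reactants: 3 2-isopropenyl-4,4,5,5-tetramethyl-1,3,2-dioxaborolane; 7 vinylmagnesium bromide; 6 (E)-(4-iodo-3-methylbut-3-en-1-yn-1-yl)trimethylsilane
Product: 10 (3R,5E)-2,6-dimethyl-8-(trimethylsilyl)octa-1,5-dien-7-yn-3-ol, via bis(alkenyl) borate complex 8 (not isolated), via allylic boronate 9 (not isolated)
Conditions: 3 + 7, NaOTf, THF, 0 °C → rt; then 6, Pd(OAc)2 (2 mol %), (Sp,Sp)-MandyPhos (2.4 mol %; antipode if the sense proves opposite), THF, 40 °C; then 30 % H2O2, pH 7 buffer, 0 °C → rt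
Reagents that add atoms: hydrogen peroxide, OO
Why: Enantioselective conjunctive cross-coupling; the alkenyl-Pd(II) from 6 binds the unhindered vinyl group of 8 and induces a 1,2-metallate shift of the isopropenyl group from boron to C6, reductive elimination forms C4–C5 with the E alkene retained, the chiral bisphosphine sets C6 (R), and the boronate is oxidised with retention.

**Step 4**
Reactants: 10 (3R,5E)-2,6-dimethyl-8-(trimethylsilyl)octa-1,5-dien-7-yn-3-ol
Product: 11 (3R,5E)-8-bromo-2,6-dimethylocta-1,5-dien-7-yn-3-ol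
Conditions: NBS (1.1 equiv), AgNO3 (10 mol %), acetone, rt, dark
Reagents that add atoms: N-bromosuccinimide, O=C1CCC(=O)N1Br
Why: Silver-catalysed desilylative bromination through a silver acetylide converts C(sp)–Si into C(sp)–Br without touching the alkenes or the alcohol.

**Step 5**
Reactants: 11 (3R,5E)-8-bromo-2,6-dimethylocta-1,5-dien-7-yn-3-ol
Product: 12 (3R,5E,7Z)-8-bromo-7-chloro-2,6-dimethylocta-1,5,7-trien-3-ol
Conditions: LiCl (3 equiv), Pd(OAc)2 (5 mol %), AcOH, rt
Reagents that add atoms: lithium chloride, [Li+].[Cl-]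
Why: Pd(II)-catalysed anti-hydrochlorination of a 1-bromoalkyne (chloride attacks the internal carbon of the Pd-bound alkyne, then protodepalladation with retention) places H trans to Cl, so Br is cis to Cl (Z).

**Step 6**
Reactants: 12 (3R,5E,7Z)-8-bromo-7-chloro-2,6-dimethylocta-1,5,7-trien-3-ol
Product: 13 (2R,3R,5E,7Z)-2,8-dibromo-1,7-dichloro-2,6-dimethylocta-5,7-dien-3-ol
Conditions: NBS (1.1 equiv), ClTi(OiPr)3 (1.1 equiv), chiral tridentate salicylaldimine–amino alcohol ligand (20 mol %, enantiomer matched to the substrate), hexanes, −20 °C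
Reagents that add atoms: N-bromosuccinimide, O=C1CCC(=O)N1Br; chlorotitanium triisopropoxide, CC(C)O[Ti](Cl)(OC(C)C)OC(C)C
Why: Proposed new method: a Ti(IV)/chiral Schiff-base-controlled anti-Markovnikov bromochlorination of a secondary 1,1-disubstituted allylic alcohol, in which the C6 alkoxide binds Ti, ligand-bound Br+ from NBS is delivered to the Si face of C7 (priorities C6 > C8 > CH3), and the bromonium is opened anti at the unhindered C8 methylene by titanium-bound chloride within the complex before free chloride can attack tertiary C7 (its cationic character is damped by the adjacent C–O–Ti dipole and the non-polar medium), so the tertiary C7–Br stereocentre (R) and the primary C–Cl are set together; closest known reaction type: Ti/Schiff-base-catalysed enantioselective bromochlorination of allylic alcohols (Br at C2, Cl at C3), which to my knowledge has not been shown to make a tertiary bromide from a 2-substituted secondary allylic alcohol.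

**Step 7**
Reactants: 13 (2R,3R,5E,7Z)-2,8-dibromo-1,7-dichloro-2,6-dimethylocta-5,7-dien-3-ol
Product: 14 (2R,3R)-3-bromo-1-[(2S,3R)-3-[(Z)-2-bromo-1-chloroethenyl]-3-methyloxiran-2-yl]-4-chloro-3-methylbutan-2-ol
Conditions: VO(acac)2 (5 mol %), TBHP (1.5 equiv, decane), CH2Cl2, 0 °C → rt
Reagents that add atoms: tert-butyl hydroperoxide, CC(C)(C)OO
Why: Vanadium-catalysed hydroxyl-directed epoxidation of a homoallylic alcohol; in the chair vanadate transition state the bulky C7 group is equatorial and the methyl cis on C3 excludes the other chairs, which gives the 4,6-syn epoxy alcohol (3R,4S), and the halovinyl alkene is too electron-poor to react.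

**Compound list**
1 | isopropenylmagnesium bromide | C=C(C)[Mg]Br | starting material
2 | bromomagnesium isopropoxy(isopropenyl)(pinacolato)borate | C=C(C)[B-]1(OC(C)C)OC(C)(C)C(C)(C)O1.[Mg+]Br | intermediate
3 | 2-isopropenyl-4,4,5,5-tetramethyl-1,3,2-dioxaborolane | C=C(C)B1OC(C)(C)C(C)(C)O1 | intermediate
4 | 1-(trimethylsilyl)buta-1,3-diyne | C#CC#C[Si](C)(C)C | starting material
5 | (E)-dimethyl[2-methyl-4-(trimethylsilyl)but-1-en-3-yn-1-yl]alane | C[Al](C)/C=C(C)/C#C[Si](C)(C)C | intermediate
6 | (E)-(4-iodo-3-methylbut-3-en-1-yn-1-yl)trimethylsilane | I/C=C(C)/C#C[Si](C)(C)C | intermediate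
7 | vinylmagnesium bromide | C=C[Mg]Br | starting material
8 | bromomagnesium isopropenyl(vinyl)(pinacolato)borate | C=C[B-]1(C(C)=C)OC(C)(C)C(C)(C)O1.[Mg+]Br | intermediate
9 | 2-[(3R,5E)-2,6-dimethyl-8-(trimethylsilyl)octa-1,5-dien-7-yn-3-yl]-4,4,5,5-tetramethyl-1,3,2-dioxaborolane | C=C(C)[C@H](B1OC(C)(C)C(C)(C)O1)C/C=C(C)/C#C[Si](C)(C)C | intermediate
10 | (3R,5E)-2,6-dimethyl-8-(trimethylsilyl)octa-1,5-dien-7-yn-3-ol | C=C(C)[C@H](O)C/C=C(C)/C#C[Si](C)(C)C | intermediate
11 | (3R,5E)-8-bromo-2,6-dimethylocta-1,5-dien-7-yn-3-ol | C=C(C)[C@H](O)C/C=C(C)/C#CBr | intermediate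
12 | (3R,5E,7Z)-8-bromo-7-chloro-2,6-dimethylocta-1,5,7-trien-3-ol | C=C(C)[C@H](O)C/C=C(C)/C(Cl)=C/Br | intermediate
13 | (2R,3R,5E,7Z)-2,8-dibromo-1,7-dichloro-2,6-dimethylocta-5,7-dien-3-ol | C[C@](Br)(CCl)[C@H](O)C/C=C(C)/C(Cl)=C/Br | intermediate
14 | (2R,3R)-3-bromo-1-[(2S,3R)-3-[(Z)-2-bromo-1-chloroethenyl]-3-methyloxiran-2-yl]-4-chloro-3-methylbutan-2-ol | C[C@](Br)(CCl)[C@H](O)C[C@@H]1O[C@@]1(C)/C(Cl)=C/Br | target

**Totals and risks**
Total steps: 7. Longest linear sequence: 6 (steps 2–7, from 4).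

Step 6 (the proposed new step). Likely failures are the Markovnikov regioisomer (tertiary chloride, primary bromide), hydride-shift (semipinacol) ketone formation, or the wrong C7 epimer. The fallback uses known chemistry, sets out from 12 and returns at 13. Directed epoxidation of the allylic alkene (VO(acac)2/TBHP, or Ti(OiPr)4/tartrate/TBHP in the matched sense) gives the erythro epoxy alcohol (1R,3E,5Z)-6-bromo-5-chloro-4-methyl-1-[(2S)-2-methyloxiran-2-yl]hexa-3,5-dien-1-ol F3. Payne rearrangement (NaOH, t-BuOH/H2O) moves the epoxide to C6–C7 with inversion at C7 and gives [(2R,3R)-3-[(2E,4Z)-5-bromo-4-chloro-3-methylpenta-2,4-dien-1-yl]-2-methyloxiran-2-yl]methanol F4. Appel chlorination (PPh3, CCl4, NaHCO3) gives (2S,3R)-3-[(2E,4Z)-5-bromo-4-chloro-3-methylpenta-2,4-dien-1-yl]-2-(chloromethyl)-2-methyloxirane F5. Opening at the tertiary carbon with anhydrous HBr (or MgBr2·OEt2) at low temperature, again with inversion at C7, gives 13; the two inversions put Br where the first epoxide oxygen was.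

Step 3. Likely failures are direct Suzuki-type transfer of an alkenyl group, the wrong alkene acting as acceptor, halide inhibition, or low er. The fallback sets out from 6 and returns at 10. Pd-catalysed Negishi coupling of 6 with the Reformatsky reagent from 2-bromo-N-methoxy-N-methylacetamide gives (E)-N-methoxy-N,4-dimethyl-6-(trimethylsilyl)hex-3-en-5-ynamide F1. Addition of 1 gives (E)-2,6-dimethyl-8-(trimethylsilyl)octa-1,5-dien-7-yn-3-one F2, which is used crude to avoid conjugation. (S)-Me-CBS/BH3·SMe2 reduction (isopropenyl as the large group) gives 10.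

Step 7. Likely failures are a sluggish reaction at the halogen-deactivated diene, acid-promoted cyclisation of the epoxy alcohol, or modest dr. The fallback sets out from 13 and returns at 14. TESOTf/2,6-lutidine gives triethyl{[(2R,3R,5E,7Z)-2,8-dibromo-1,7-dichloro-2,6-dimethylocta-5,7-dien-3-yl]oxy}silane F6. Reagent-controlled Shi epoxidation (L-fructose-derived ketone as assigned by the spiro model, Oxone, pH 10.5 buffer, MeCN/DMM, 0 °C) gives the silyl ether of the target, triethyl{[(2R,3R)-3-bromo-1-[(2S,3R)-3-[(Z)-2-bromo-1-chloroethenyl]-3-methyloxiran-2-yl]-4-chloro-3-methylbutan-2-yl]oxy}silane F7; the silyl ether blocks base-induced closure of the bromohydrin. Buffered HF·pyridine at 0 °C gives 14.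

**Further compounds**
F1 | step 3 | (E)-N-methoxy-N,4-dimethyl-6-(trimethylsilyl)hex-3-en-5-ynamide | CON(C)C(=O)C/C=C(C)/C#C[Si](C)(C)C
F2 | step 3 | (E)-2,6-dimethyl-8-(trimethylsilyl)octa-1,5-dien-7-yn-3-one | C=C(C)C(=O)C/C=C(C)/C#C[Si](C)(C)C
F3 | step 6 | (1R,3E,5Z)-6-bromo-5-chloro-4-methyl-1-[(2S)-2-methyloxiran-2-yl]hexa-3,5-dien-1-ol | C[C@]1(CO1)[C@H](O)C/C=C(C)/C(Cl)=C/Br
F4 | step 6 | [(2R,3R)-3-[(2E,4Z)-5-bromo-4-chloro-3-methylpenta-2,4-dien-1-yl]-2-methyloxiran-2-yl]methanol | C[C@]1(CO)O[C@@H]1C/C=C(C)/C(Cl)=C/Br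
F5 | step 6 | (2S,3R)-3-[(2E,4Z)-5-bromo-4-chloro-3-methylpenta-2,4-dien-1-yl]-2-(chloromethyl)-2-methyloxirane | C[C@]1(CCl)O[C@@H]1C/C=C(C)/C(Cl)=C/Br
F6 | step 7 | triethyl{[(2R,3R,5E,7Z)-2,8-dibromo-1,7-dichloro-2,6-dimethylocta-5,7-dien-3-yl]oxy}silane | C[C@](Br)(CCl)[C@H](O[Si](CC)(CC)CC)C/C=C(C)/C(Cl)=C/Br
F7 | step 7 | triethyl{[(2R,3R)-3-bromo-1-[(2S,3R)-3-[(Z)-2-bromo-1-chloroethenyl]-3-methyloxiran-2-yl]-4-chloro-3-methylbutan-2-yl]oxy}silane | C[C@](Br)(CCl)[C@H](O[Si](CC)(CC)CC)C[C@@H]1O[C@@]1(C)/C(Cl)=C/Br
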